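## Retrosynthetic overview

1. The flavanone ring is formed last, by an enantioselective oxa-Michael closure of a 2'-hydroxychalcone. That chalcone comes from a Claisen–Schmidt condensation of an aryl aldehyde on the cyclohexene with 2,4-dihydroxyacetophenone.
2. The cyclohexene (three stereocentres, all-trans Ar/COAr/Ar) is formed first, in one step. The reaction is a catalytic, enantioselective, exo, ortho/para-selective Diels–Alder reaction of 2,2',4,4'-tetrahydroxychalcone with an (E)-1-aryl-3-methylbutadiene. The aryl ring of the diene carries a CHO that later becomes the flavanone B-ring attachment.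
3. The diene comes from Suzuki coupling of 5-iodo-2,4-dihydroxybenzaldehyde with an (E)-dienyl-Bpin made from 2-methylbut-1-en-3-yne. The dienophile comes from a Claisen–Schmidt condensation.

Assumptions: the two chiral catalysts (10 and 13) are purchased, and their hands are chosen to give the depicted series, to be confirmed by screening.

## Route

**Step 1**
Reactants: 1 (2,4-dihydroxybenzaldehyde), 2 (N-iodosuccinimide)
Product: 3 (2,4-dihydroxy-5-iodobenzaldehyde)
Conditions: NIS (1.05 equiv), MeCN, 0 °C → rt, 2 h
Reagents that add atoms: NIS, O=C1CCC(=O)N1I (iodine)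
Why: Electrophilic aromatic iodination goes to C5, which is para to the 2-OH and ortho to the 4-OH. The position between the two OH groups (C3) is hindered.

**Step 2**
Reactants: 4 (2-methylbut-1-en-3-yne), 5 (pinacolborane)
Product: 6 ((E)-2-(3-methylbuta-1,3-dien-1-yl)-4,4,5,5-tetramethyl-1,3,2-dioxaborolane)
Conditions: HBpin (1.0 equiv), Cp2Zr(H)Cl (5 mol%), CH2Cl2, sealed tube, rt, 12 h
Reagents that add atoms: HBpin, B1OC(C)(C)C(C)(C)O1 (B and pinacol)
Why: Zr-catalysed hydroboration of the terminal alkyne is syn and gives the E-dienylboronate. The 1,1-disubstituted alkene is untouched.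

**Step 3**
Reactants: 3, 6
Product: 7 ((E)-2,4-dihydroxy-5-(3-methylbuta-1,3-dien-1-yl)benzaldehyde)
Conditions: Pd(OAc)2 (5 mol%), SPhos (10 mol%), K3PO4 (4 equiv), dioxane/H2O 4:1, 60 °C, 4 h
Reagents that add atoms: none
Why: Suzuki–Miyaura coupling retains the E geometry. Free phenolates are tolerated in aqueous base and the aryl iodide couples under mild conditions, so no protecting groups are needed.

**Step 4**
Reactants: 1 (2,4-dihydroxybenzaldehyde), 8 (2,4-dihydroxyacetophenone)
Product: 9 ((E)-1,3-bis(2,4-dihydroxyphenyl)prop-2-en-1-one, 2,2',4,4'-tetrahydroxychalcone)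
Conditions: KOH (10 equiv), EtOH/H2O, rt, 72 h, N2; then 2 M HCl to pH 3 at 0 °C
Reagents that add atoms: none
Why: Claisen–Schmidt condensation. The chalcone is stable as its phenolate, and cold acidification avoids cyclisation to the flavanone.

**Step 5**
Reactants: 7 ((E)-dienyl aldehyde, 1.0 equiv), 9 (chalcone, 2.0 equiv)
Product: 11 (all-trans Diels–Alder adduct aldehyde)
Conditions: 10 (3,3'-bis(2,4,6-triisopropylphenyl)-BINOL N-triflylphosphoramide, 10 mol%; enantiomer chosen for the configuration of 11), 4 Å MS, 1,2-dichloroethane, 40 °C, 48 h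
Reagents that add atoms: none (the catalyst is not incorporated)
Why: Proposed new method: the chiral Brønsted acid 10 binds the chelated o-hydroxyaryl enone of 9 through two H-bonds (P–NHTf···O=C and P=O···H–O-2'). This fixes the enone conformation and lowers the LUMO, and the 2,4,6-triisopropylphenyl walls shield one enone face. The aryl diene approaches the open face through an exo, asynchronous transition state. The diene CH2 terminus bonds to the β-carbon first, giving the ortho/para regiochemistry. The E-chalcone with exo approach gives the all-trans (Ar/COAr/Ar) cyclohexene, which sets C3, C4 and C5 in one step. The closest known reactions are Yamamoto-type Brønsted-acid Diels–Alder reactions of enones and ligand–boron-catalysed Diels–Alder reactions of 2'-hydroxychalcones. The new element is a metal- and boron-free, exo-selective, enantioselective Diels–Alder reaction of an unprotected polyhydroxychalcone with an aryl-substituted diene. All three ring substituents are equatorial, so C4 (α to the ketone) cannot be scrambled later.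

**Step 6**
Reactants: 11, 8 (2,4-dihydroxyacetophenone, 1.5 equiv)
Product: 12 (Diels–Alder adduct bearing the (E)-2'-hydroxychalcone)
Conditions: KOH (12 equiv), MeOH/H2O, rt, 72 h, N2; then 2 M HCl to pH 3 at 0 °C
Reagents that add atoms: none
Why: Claisen–Schmidt condensation. The hindered tertiary α-carbon of the adduct ketone does not condense, and the adduct's aryl ketone is deactivated as its phenolate. Any epimerisation at C4 returns to the all-equatorial isomer.

**Step 7**
Reactants: 12
Product: 14 (guangsangon N)
Conditions: 13 (quinidine- or quinine-derived squaramide, 10 mol%; whichever delivers the (2S) centre), CH2Cl2, 0 °C, 72 h, stop at about 80% conversion; prep-HPLC to upgrade dr if needed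
Reagents that add atoms: none (isomerisation)
Why: Bifunctional-base-catalysed intramolecular oxa-Michael addition of the 2'-OH to the enone, as in known flavanone syntheses. The squaramide binds the enone and the quinuclidine deprotonates the phenol. The catalyst sets the (2S) centre kinetically, and stopping early limits retro-Michael erosion.

## Compound list
1 | 2,4-dihydroxybenzaldehyde | O=Cc1ccc(O)cc1O | starting material
2 | N-iodosuccinimide | O=C1CCC(=O)N1I | starting material
3 | 2,4-dihydroxy-5-iodobenzaldehyde | O=Cc1cc(I)c(O)cc1O | intermediate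
4 | 2-methylbut-1-en-3-yne | C=C(C)C#C | starting material
5 | pinacolborane | B1OC(C)(C)C(C)(C)O1 | starting material
6 | (E)-2-(3-methylbuta-1,3-dienyl)-Bpin | C=C(C)/C=C/B1OC(C)(C)C(C)(C)O1 | intermediate
7 | (E)-2,4-dihydroxy-5-(3-methylbuta-1,3-dienyl)benzaldehyde | C=C(C)/C=C/c1cc(C=O)c(O)cc1O | intermediate
8 | 2,4-dihydroxyacetophenone | CC(=O)c1ccc(O)cc1O | starting material
9 | (E)-2,2',4,4'-tetrahydroxychalcone | O=C(/C=C/c1ccc(O)cc1O)c1ccc(O)cc1O | intermediate
10 | 3,3'-bis(2,4,6-triisopropylphenyl)-1,1'-binaphthyl-2,2'-diyl N-triflylphosphoramide (one enantiomer; the SMILES shows connectivity only) | O=P1(NS(=O)(=O)C(F)(F)F)Oc2c(-c3c(C(C)C)cc(C(C)C)cc3C(C)C)cc3ccccc3c2-c2c(O1)c(-c1c(C(C)C)cc(C(C)C)cc1C(C)C)cc1ccccc21 | starting material (purchased chiral catalyst)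
11 | all-trans Diels–Alder adduct aldehyde | CC1=C[C@@H](c2cc(C=O)c(O)cc2O)[C@H](C(=O)c2ccc(O)cc2O)[C@@H](c2ccc(O)cc2O)C1 | intermediate
12 | adduct bearing the (E)-2'-hydroxychalcone | CC1=C[C@@H](c2cc(/C=C/C(=O)c3ccc(O)cc3O)c(O)cc2O)[C@H](C(=O)c2ccc(O)cc2O)[C@@H](c2ccc(O)cc2O)C1 | intermediate
13 | 9-amino-9-deoxy-epi-quinidine or 9-amino-9-deoxy-epi-quinine 3,5-bis(CF3)phenyl squaramide (the SMILES omits its stereocentres) | COC1=CC2=C(C=CN=C2C=C1)C(C3CC4CCN3CC4C=C)NC5=C(C(=O)C5=O)NC6=CC(=CC(=C6)C(F)(F)F)C(F)(F)F | starting material (purchased chiral catalyst)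
14 | guangsangon N | CC1=C[C@@H](c2cc([C@@H]3CC(=O)c4ccc(O)cc4O3)c(O)cc2O)[C@H](C(=O)c2ccc(O)cc2O)[C@@H](c2ccc(O)cc2O)C1 | target

## Summary

Total steps: 7. Longest linear sequence: 5 (steps 1 → 3 → 5 → 6 → 7).

Three steps most likely to fail:
1. **Step 5 (proposed new Diels–Alder).** The electron-rich hydroxyaryl diene may protonate or oligomerise under the strong acid, the chalcone may cyclise to a flavanone, and exo selectivity may be low. Fallback: the known chiral ligand/arylboronic acid (boron-chelate) Lewis-acid Diels–Alder of 2'-hydroxychalcones, applied to 7 and 9 with MOM protection of the phenols if needed. The exo (all-trans) adduct would be separated from the endo adduct by preparative HPLC.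
2. **Step 7 (oxa-Michael).** The closure is reversible and the B-ring is electron-rich, so conversion, ee and dr may be modest. Fallback: cyclise 12 non-selectively (NaOAc, EtOH, reflux), then separate the (2S)/(2R) diastereomers by preparative reverse-phase HPLC.
3. **Step 6 (Claisen–Schmidt on the polyphenol).** Yields may be low with eight free phenols under strong base. Fallback: a neutral Wittig olefination of aldehyde 11 with the stabilised ylide Ph3P=CH–C(O)-(2,4-dihydroxyphenyl), made from 2-bromo-1-(2,4-dihydroxyphenyl)ethanone and PPh3, which avoids the aldol pathway.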